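**Plan**

- **Numbering:** the upper flavan is O1, C2, C3, C4, C4a to C8a (rings A, C, B). The lower flavan carries primes (rings D, F, E). The two units are joined C4–C6'.
- **Cuts:** after the seven O-benzyl groups, the retrosynthesis cuts C4'–C4a' (ring F), O1'–C2' and C4–C6'. In the upper unit it then cuts the C4 leaving group back to C4–H, C4–C4a (ring C) and O1–C2. Both halves lead back to one epoxy alcohol.
- **Enabling feature:** C4' is a plain CH2 between ring D carbon C4a' (ortho to O1', para to O7') and the carbinol C3'. Ring F is therefore the opened form of an aryl 1-arylglycidyl ether that already holds C2' and C3'.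
- **Forward order:** rings B and E come with the aldehyde, ring A with 3-(benzyloxy)phenol and ring D with resorcinol. Ring C closes first, C4 is oxidised and arylated, the second glycidyl unit is attached to O1', and ring F closes last.
- **Stereochemistry:** one Sharpless kinetic resolution with D-(−)-DIPT sets C3/C3' and the carbinol carbon. Mitsunobu inversion turns that carbon into C2/C2' (2,3-cis). C4 follows by substrate control, with attack anti to the cis 2-aryl and 3-benzyloxy groups.

Key step: step 10

Remark: the SMILES is read as ent-epifisetinidol-(4α→6)-ent-epifisetinidol, with the upper unit (2S,3S,4R) and 2,3-cis-3,4-trans and the lower unit (2'S,3'S) and 2,3-cis. 3-(Benzyloxy)phenol is taken as commercial.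

Step 1
Reactants: 1 3,4-bis(benzyloxy)benzaldehyde
Product: 2 (±)-1-[3,4-bis(benzyloxy)phenyl]prop-2-en-1-ol
Conditions: CH2=CHMgBr (1.2 equiv), THF, 0 °C; then H2O
Reagents that add atoms: vinylmagnesium bromide, C=C[Mg]Br
Why: Grignard 1,2-addition of a vinyl nucleophile to an aromatic aldehyde is reliable, the benzyl ethers are inert, and the new carbinol centre is deliberately left racemic for resolution in step 2.

Step 2
Reactants: 2 (±)-1-[3,4-bis(benzyloxy)phenyl]prop-2-en-1-ol
Product: 3 (R)-[3,4-bis(benzyloxy)phenyl][(2S)-oxiran-2-yl]methanol (erythro epoxy alcohol)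
Conditions: Ti(OiPr)4 (0.15 equiv), D-(−)-DIPT (0.18 equiv), t-BuOOH (0.45 equiv), 4 Å MS, CH2Cl2, −20 °C
Reagents that add atoms: tert-butyl hydroperoxide, CC(C)(C)OO
Why: In the Sharpless kinetic resolution with D-(−)-DIPT the (S)-allylic alcohol is epoxidised much faster than its antipode and on the face that gives the erythro product, so stopping short of half conversion sets both centres of 3 by reagent control and leaves the (R)-alcohol to be separated.

Step 3
Reactants: 3 (R)-[3,4-bis(benzyloxy)phenyl][(2S)-oxiran-2-yl]methanol; 4 3-(benzyloxy)phenol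
Product: 5 (2S)-2-{(S)-[3-(benzyloxy)phenoxy][3,4-bis(benzyloxy)phenyl]methyl}oxirane (threo epoxy ether)
Conditions: PPh3, DIAD, toluene, 0 °C
Reagents that add atoms: none
Why: In this Mitsunobu etherification the phenol displaces the oxyphosphonium group by SN2 with inversion, turning the erythro alcohol into the threo (S,S) ether, while the nonpolar solvent and low temperature hold back ionisation of the benzylic centre and the epoxide stays a spectator as in the preparation of aryl glycidyl ethers from glycidol.

Step 4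
Reactants: 5 threo epoxy ether
Product: 6 (2S,3S)-7-(benzyloxy)-2-[3,4-bis(benzyloxy)phenyl]chroman-3-ol (tri-O-benzyl-ent-epifisetinidol, 2,3-cis)
Conditions: AuCl3 (5 mol %), AgOTf (15 mol %), ClCH2CH2Cl (0.01 M), 0 °C → rt
Reagents that add atoms: none
Why: This intramolecular Friedel–Crafts epoxy-arene cyclisation opens the terminal epoxide carbon (6-endo-tet) through the ring A position para to the benzyloxy group, and because no bond to either stereocentre breaks the threo ether is carried into the 2,3-cis chroman-3-ol, which also rehearses step 10 on a simple substrate.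

Step 5
Reactants: 6 tri-O-benzyl-ent-epifisetinidol
Product: 7 (2S,3S)-3,7-bis(benzyloxy)-2-[3,4-bis(benzyloxy)phenyl]chroman
Conditions: NaH, BnBr, DMF, 0 °C → rt
Reagents that add atoms: benzyl bromide, BrCc1ccccc1
Why: Williamson etherification of the secondary alkoxide leaves the aryl benzyl ethers and both stereocentres untouched, and the 3-O-benzyl group later shields one face of C4 and is removed with the other benzyl groups at the end.

Step 6
Reactants: 7 tetra-O-benzyl flavan
Product: 8 (2S,3S,4R)-3,7-bis(benzyloxy)-2-[3,4-bis(benzyloxy)phenyl]-4-(2-ethoxyethoxy)chroman (2,3-cis-3,4-trans)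
Conditions: DDQ (2 equiv), HOCH2CH2OEt (5 equiv), CH2Cl2, rt
Reagents that add atoms: 2-ethoxyethanol, CCOCCO
Why: In the DDQ benzylic oxidation known for protected flavan-3-ols, hydride is abstracted from C4, whose cation is stabilised by O7 (para) and O1 (ortho), and the alcohol adds on the face opposite the cis 2-aryl and 3-benzyloxy groups to give the 3,4-trans ether under substrate control, a centre that is ionised again in step 7.

Step 7
Reactants: 8 4-(2-ethoxyethoxy)flavan; 9 resorcinol (5 equiv)
Product: 10 4-{(2S,3S,4R)-3,7-bis(benzyloxy)-2-[3,4-bis(benzyloxy)phenyl]chroman-4-yl}benzene-1,3-diol (2,3-cis-3,4-trans)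
Conditions: BF3·OEt2 (30 mol %), CH2Cl2–Et2O, 0 °C → rt
Reagents that add atoms: none
Why: In this Lewis-acid Friedel–Crafts flavanylation of a phenol, the classical entry to 4-arylflavan-3-ols, loss of the 2-ethoxyethoxy group gives the C4 benzylic cation, excess resorcinol (its C4 and C6 being equivalent) attacks through the carbon para to one hydroxyl, and C4 is set by substrate control because the face bearing the cis 2-aryl and 3-benzyloxy groups is blocked.

Step 8
Reactants: 10 4-(2,4-dihydroxyphenyl)flavan; 3 erythro epoxy alcohol (1.05 equiv)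
Product: 11 5-{(S)-[3,4-bis(benzyloxy)phenyl][(2S)-oxiran-2-yl]methoxy}-2-{(2S,3S,4R)-3,7-bis(benzyloxy)-2-[3,4-bis(benzyloxy)phenyl]chroman-4-yl}phenol
Conditions: PPh3, DIAD, toluene, 0 °C
Reagents that add atoms: none
Why: Mitsunobu etherification with SN2 inversion, as in step 3, sets C2' as (S) and so the threo array, and one equivalent of the bulky secondary alcohol should go to the open hydroxyl para to the flavanyl group because the other hydroxyl is buried next to the C4 substituent.

Step 9
Reactants: 11 mono-etherified diphenol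
Product: 12 (2S,3S,4R)-3,7-bis(benzyloxy)-4-[2-(benzyloxy)-4-{(S)-[3,4-bis(benzyloxy)phenyl][(2S)-oxiran-2-yl]methoxy}phenyl]-2-[3,4-bis(benzyloxy)phenyl]chroman
Conditions: BnBr, K2CO3, DMF, rt
Reagents that add atoms: benzyl bromide, BrCc1ccccc1
Why: Williamson etherification with a carbonate base alkylates the remaining hindered phenol without opening the epoxide, makes ring D a resorcinol diether and removes the only acidic proton before the Lewis-acid step.

Step 10
Reactants: 12 threo epoxy ether on O1' of the 4-aryl upper flavan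
Product: 13 (2S,3S)-7-(benzyloxy)-6-{(2S,3S)-3,7-bis(benzyloxy)-2-[3,4-bis(benzyloxy)phenyl]chroman-4-yl}-2-[3,4-bis(benzyloxy)phenyl]chroman-3-ol (hepta-O-benzyl target, C4 unchanged with its aryl group trans to the 3-benzyloxy group, free 3'-hydroxyl)
Conditions: AuCl3 (5 mol %), AgOTf (15 mol %), ClCH2CH2Cl (0.005 M), 0 °C → rt
Reagents that add atoms: none
Why: The cationic gold Lewis acid made from AuCl3 and AgOTf binds the epoxide oxygen, ring D attacks the terminal carbon C4' through C4a' in an SN2-like manner, and loss of the C4a' proton from the arenium ion restores aromaticity and frees the 3'-hydroxyl. The closest known reaction type is the intramolecular Friedel–Crafts epoxy-arene cyclisation of aryl glycidyl ethers to chroman-3-ols, which is also known for 1-aryl glycidyl ethers leading to flavan-3-ols and is rehearsed in step 4. Ring F closes in the 6-endo-tet mode, because the 5-exo alternative needs attack at the internal, more hindered C3', for which the short O1'–C2' tether cannot line up C4a' behind the C3'–O bond. No stereocentre is created, since the C2'–O1', C2'–C3' and C3'–O bonds stay intact and the threo (S,S) ether is carried into the 2',3'-cis chromanol. Site selectivity on ring D is needed between C4a' and C8'; C4a' should win because it is para to the 7'-benzyloxy group and unflanked whereas C8' lies between two alkoxy groups, and the equally electron-rich ring A can react only intermolecularly and is kept out by high dilution. Chemoselectivity is needed between epoxide activation and ionisation of the C2' benzylic aryl ether, which the catalytic promoter at or below room temperature and the destabilising oxygen on the adjacent C3' should secure.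

Step 11
Reactants: 13 hepta-O-benzyl target
Product: 14 (2S,3S,4R)-2-(3,4-dihydroxyphenyl)-4-[(2S,3S)-2-(3,4-dihydroxyphenyl)-3,7-dihydroxychroman-6-yl]chroman-3,7-diol (CNP0187520.4)
Conditions: H2 (1 atm), Pd(OH)2/C, THF–MeOH, rt
Reagents that add atoms: none
Why: Catalytic hydrogenolysis of all seven O-benzyl groups is the standard last step for benzylated proanthocyanidins, the cyclic benzylic C–O bonds and the C4–C6' bond react far more slowly, and no stereocentre is involved.

**Compound list**

1 | 3,4-bis(benzyloxy)benzaldehyde | O=Cc1ccc(OCc2ccccc2)c(OCc2ccccc2)c1 | starting material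
2 | (±)-1-[3,4-bis(benzyloxy)phenyl]prop-2-en-1-ol | C=CC(O)c1ccc(OCc2ccccc2)c(OCc2ccccc2)c1 | intermediate
3 | (R)-[3,4-bis(benzyloxy)phenyl][(2S)-oxiran-2-yl]methanol | O[C@H](c1ccc(OCc3ccccc3)c(OCc3ccccc3)c1)[C@@H]4CO4 | intermediate
4 | 3-(benzyloxy)phenol | Oc1cccc(OCc2ccccc2)c1 | starting material
5 | (2S)-2-{(S)-[3-(benzyloxy)phenoxy][3,4-bis(benzyloxy)phenyl]methyl}oxirane | c3ccccc3COc1cccc(c1)O[C@@H](c1ccc(OCc3ccccc3)c(OCc3ccccc3)c1)[C@@H]4CO4 | intermediate
6 | (2S,3S)-7-(benzyloxy)-2-[3,4-bis(benzyloxy)phenyl]chroman-3-ol | c3ccccc3COc1ccc2c(c1)O[C@@H](c1ccc(OCc3ccccc3)c(OCc3ccccc3)c1)[C@@H](O)C2 | intermediate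
7 | (2S,3S)-3,7-bis(benzyloxy)-2-[3,4-bis(benzyloxy)phenyl]chroman | c3ccccc3COc1ccc2c(c1)O[C@@H](c1ccc(OCc3ccccc3)c(OCc3ccccc3)c1)[C@@H](OCc3ccccc3)C2 | intermediate
8 | (2S,3S,4R)-3,7-bis(benzyloxy)-2-[3,4-bis(benzyloxy)phenyl]-4-(2-ethoxyethoxy)chroman | c3ccccc3COc1ccc2c(c1)O[C@@H](c1ccc(OCc3ccccc3)c(OCc3ccccc3)c1)[C@@H](OCc3ccccc3)[C@@H]2OCCOCC | intermediate
9 | resorcinol | Oc1cccc(O)c1 | starting material
10 | 4-{(2S,3S,4R)-3,7-bis(benzyloxy)-2-[3,4-bis(benzyloxy)phenyl]chroman-4-yl}benzene-1,3-diol | c3ccccc3COc1ccc2c(c1)O[C@@H](c1ccc(OCc3ccccc3)c(OCc3ccccc3)c1)[C@@H](OCc3ccccc3)[C@@H]2c1ccc(O)cc1O | intermediate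
11 | 10 etherified at the hydroxyl para to the flavanyl group with the (S)-[3,4-bis(benzyloxy)phenyl][(2S)-oxiran-2-yl]methyl group, ortho hydroxyl free | c3ccccc3COc1ccc2c(c1)O[C@@H](c1ccc(OCc3ccccc3)c(OCc3ccccc3)c1)[C@@H](OCc3ccccc3)[C@@H]2c1ccc(cc1O)O[C@@H](c1ccc(OCc3ccccc3)c(OCc3ccccc3)c1)[C@@H]4CO4 | intermediate
12 | 7'-O-benzyl ether of 11 (precursor of the key step) | c3ccccc3COc1ccc2c(c1)O[C@@H](c1ccc(OCc3ccccc3)c(OCc3ccccc3)c1)[C@@H](OCc3ccccc3)[C@@H]2c1ccc(cc1OCc3ccccc3)O[C@@H](c1ccc(OCc3ccccc3)c(OCc3ccccc3)c1)[C@@H]4CO4 | intermediate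
13 | hepta-O-benzyl target with free 3'-hydroxyl (product of the key step) | c3ccccc3COc1ccc2c(c1)O[C@@H](c1ccc(OCc3ccccc3)c(OCc3ccccc3)c1)[C@@H](OCc3ccccc3)[C@@H]2c1cc2c(cc1OCc3ccccc3)O[C@@H](c1ccc(OCc3ccccc3)c(OCc3ccccc3)c1)[C@@H](O)C2 | intermediate
14 | ent-epifisetinidol-(4α→6)-ent-epifisetinidol (CNP0187520.4) | Oc1ccc2c(c1)O[C@@H](c1ccc(O)c(O)c1)[C@@H](O)[C@@H]2c1cc2c(cc1O)O[C@@H](c1ccc(O)c(O)c1)[C@@H](O)C2 | target

Total step count: 11.
Longest linear sequence: 11 steps (1 to 14). Epoxy alcohol 3 is taken from the same batch for steps 3 and 8.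

**Steps most likely to fail**

**Step 10.**
- **What may go wrong:** acid-induced heterolysis of the electron-rich C2'–O1' benzylic ether, closure through C8', or intermolecular alkylation of ring A may compete with closure of ring F.
- **Fallback:** the polarity is reversed, so that ring D acts as an aryl anion under non-acidic conditions. The fallback sets out from 8.
- **Ring D with bromine in place:** the arylation of step 7 is run with 4-bromoresorcinol (Oc1ccc(Br)c(O)c1), whose only open position activated by both hydroxyls and unflanked is C6. This should give the bromo diphenol F1 with bromine on C4a'.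
- **Etherification and protection:** Mitsunobu etherification with 3 at the more acidic, less shielded hydroxyl next to bromine gives the bromo epoxy ether F2. Benzylation (BnBr, K2CO3, DMF) gives the bromo analogue of 12, F3.
- **Ring closure:** bromine–lithium exchange (n-BuLi, THF, −95 °C) followed by MgBr2·OEt2 closes ring F by a Parham-type cyclialkylation at the terminal carbon. The route is rejoined at 13.

**Step 6.**
- **What may go wrong:** ring A lacks a 5-oxygen, so hydride abstraction at C4 may be sluggish. It may also have to compete with abstraction at C2, which is a dialkoxybenzylic ether position, or run on to over-oxidation.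
- **Fallback:** the C4 leaving group is brought in before ring C is closed. The fallback sets out from 5.
- **Building the sulfoxide:** thiophenol with Et3N in MeOH opens the terminal epoxide carbon to the hydroxy sulfide F4. NaH and BnBr give its benzyl ether F5, and one equivalent of mCPBA at −78 °C gives the sulfoxide F6 (mixed at sulfur).
- **Ring closure and coupling:** trifluoroacetic anhydride in CH2Cl2 triggers a Pummerer cyclisation in which ring A traps the thionium ion para to its benzyloxy group. This gives the 4-(phenylthio)flavan F7, and either C4 epimer serves. Thiophilic activation with AgBF4 in the presence of excess resorcinol then regenerates the C4 cation, and the route is rejoined at 10.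

**Step 8.**
- **What may go wrong:** poor discrimination between the two phenols, double etherification, or partial ionisation of the activated alcohol may erode site selectivity and the integrity of C2'.
- **Fallback:** the phenols are told apart before the valuable epoxy alcohol is committed. The fallback sets out from 10.
- **Differentiation of the phenols:** pivaloyl chloride with Et3N at −20 °C acylates the open hydroxyl to the monopivalate F8. BnBr and K2CO3 benzylate the hindered hydroxyl to the pivalate benzyl ether F9, and NaOMe in MeOH releases the monophenol F10.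
- **Etherification:** a Mitsunobu reaction of this single phenol with 3 then gives the fully protected epoxy ether directly. The route is rejoined at 12.

**Further compounds**

F1 | step 10 | 4-bromo-6-{(2S,3S)-3,7-bis(benzyloxy)-2-[3,4-bis(benzyloxy)phenyl]chroman-4-yl}benzene-1,3-diol (3,4-trans) | c3ccccc3COc1ccc2c(c1)O[C@@H](c1ccc(OCc3ccccc3)c(OCc3ccccc3)c1)[C@@H](OCc3ccccc3)[C@@H]2c1cc(Br)c(O)cc1O
F2 | step 10 | F1 etherified at the hydroxyl next to bromine with the (S)-[3,4-bis(benzyloxy)phenyl][(2S)-oxiran-2-yl]methyl group | c3ccccc3COc1ccc2c(c1)O[C@@H](c1ccc(OCc3ccccc3)c(OCc3ccccc3)c1)[C@@H](OCc3ccccc3)[C@@H]2c1cc(Br)c(cc1O)O[C@@H](c1ccc(OCc3ccccc3)c(OCc3ccccc3)c1)[C@@H]4CO4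
F3 | step 10 | benzyl ether of F2 (4a'-bromo analogue of 12) | c3ccccc3COc1ccc2c(c1)O[C@@H](c1ccc(OCc3ccccc3)c(OCc3ccccc3)c1)[C@@H](OCc3ccccc3)[C@@H]2c1cc(Br)c(cc1OCc3ccccc3)O[C@@H](c1ccc(OCc3ccccc3)c(OCc3ccccc3)c1)[C@@H]4CO4
F4 | step 6 | 1-[3-(benzyloxy)phenoxy]-1-[3,4-bis(benzyloxy)phenyl]-3-(phenylthio)propan-2-ol, both centres as in 5 | c3ccccc3COc1cccc(c1)O[C@@H](c1ccc(OCc3ccccc3)c(OCc3ccccc3)c1)[C@@H](O)CSc1ccccc1
F5 | step 6 | 2-O-benzyl ether of F4 | c3ccccc3COc1cccc(c1)O[C@@H](c1ccc(OCc3ccccc3)c(OCc3ccccc3)c1)[C@@H](OCc3ccccc3)CSc1ccccc1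
F6 | step 6 | sulfoxide of F5 (mixed at sulfur) | c3ccccc3COc1cccc(c1)O[C@@H](c1ccc(OCc3ccccc3)c(OCc3ccccc3)c1)[C@@H](OCc3ccccc3)CS(=O)c1ccccc1
F7 | step 6 | (2S,3R)-3,7-bis(benzyloxy)-2-[3,4-bis(benzyloxy)phenyl]-4-(phenylthio)chroman, drawn as the 3,4-trans epimer | c3ccccc3COc1ccc2c(c1)O[C@@H](c1ccc(OCc3ccccc3)c(OCc3ccccc3)c1)[C@@H](OCc3ccccc3)[C@@H]2Sc1ccccc1
F8 | step 8 | monopivalate of 10 at the hydroxyl para to the flavanyl group | c3ccccc3COc1ccc2c(c1)O[C@@H](c1ccc(OCc3ccccc3)c(OCc3ccccc3)c1)[C@@H](OCc3ccccc3)[C@@H]2c1ccc(OC(=O)C(C)(C)C)cc1O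
F9 | step 8 | benzyl ether of F8 | c3ccccc3COc1ccc2c(c1)O[C@@H](c1ccc(OCc3ccccc3)c(OCc3ccccc3)c1)[C@@H](OCc3ccccc3)[C@@H]2c1ccc(OC(=O)C(C)(C)C)cc1OCc3ccccc3
F10 | step 8 | 3-(benzyloxy)-4-{(2S,3S)-3,7-bis(benzyloxy)-2-[3,4-bis(benzyloxy)phenyl]chroman-4-yl}phenol (3,4-trans) | c3ccccc3COc1ccc2c(c1)O[C@@H](c1ccc(OCc3ccccc3)c(OCc3ccccc3)c1)[C@@H](OCc3ccccc3)[C@@H]2c1ccc(O)cc1OCc3ccccc3
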